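The lactone is opened at its O2–C1 bond, and the remaining C4a–C4–C3(O)–C1' array that links ring A to the side chain through the pyranone ring is recognised as the signature of an enantioselective conjunctive cross-coupling. The key step exploits exactly this benzyl–carbinol–alkyl motif: a vinylboron ate complex that carries the ketal-masked 7-oxoundecyl chain on boron meets the aryl triflate of ring A under chiral palladium catalysis. A palladium-induced 1,2-metallate shift moves the chain from boron to the future C3, creating the C3–C1' bond and the C3 stereocentre while C4 is arylated. Boron at C3 then becomes the ring oxygen, which closes the lactone onto the ortho ester.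

Key step: step 4

Remark on numbering: atoms are numbered as in isochroman-1-one (C1 carbonyl, O2, C3, C4, C4a to C8a); ring A is the benzene ring and C1' is the chain carbon on C3.
Assumption: the MandyPhos antipode that gives (R)-11 is taken to be (Rp,Rp) by analogy with the reported sense of induction of this ligand class. Should the first run give the (S)-series, the (Sp,Sp) antipode is used under the same conditions.

Step 1
Reactants: 1 7-bromoheptanenitrile; 2 n-butylmagnesium chloride
Product: 4 11-bromoundecan-5-one, via chloromagnesium ketimide 3 (not isolated)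
Conditions: n-BuMgCl (1.2 equiv), Et2O–toluene, 0 °C to 40 °C; then 2 M HCl, rt
Reagents that add atoms: water, O
Why: Grignard addition to a nitrile stops at the magnesium ketimide 3, the primary bromide is inert without a transition-metal catalyst, and acidic hydrolysis of the ketimide releases the ketone.

Step 2
Reactants: 4 11-bromoundecan-5-one
Product: 5 2-(6-bromohexyl)-2-butyl-1,3-dioxolane
Conditions: ethylene glycol, p-TsOH·H2O (cat.), toluene, reflux, Dean–Stark
Reagents that add atoms: ethylene glycol, OCCO
Why: Acid-catalysed ketalisation with azeotropic removal of water masks the ketone against the Grignard and borate chemistry of step 4 and leaves the primary bromide untouched.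

Step 3
Reactants: 6 methyl 2-hydroxy-4,6-dimethoxybenzoate
Product: 7 methyl 2,4-dimethoxy-6-{[(trifluoromethyl)sulfonyl]oxy}benzoate
Conditions: Tf2O, pyridine, CH2Cl2, 0 °C to rt
Reagents that add atoms: trifluoromethanesulfonic anhydride, O=S(=O)(OS(=O)(=O)C(F)(F)F)C(F)(F)F
Why: O-Sulfonylation (triflation) of the chelated phenol turns the aryl C–O bond at the future C4a into a cross-coupling handle without touching the ester.

Step 4
Reactants: 5 2-(6-bromohexyl)-2-butyl-1,3-dioxolane; 8 2-ethenyl-4,4,5,5-tetramethyl-1,3,2-dioxaborolane (vinylboronic acid pinacol ester); 7 methyl 2,4-dimethoxy-6-{[(trifluoromethyl)sulfonyl]oxy}benzoate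
Product: 11 methyl 2-[(2R)-8-(2-butyl-1,3-dioxolan-2-yl)-2-(4,4,5,5-tetramethyl-1,3,2-dioxaborolan-2-yl)octyl]-4,6-dimethoxybenzoate, via Grignard reagent 9 (not isolated), via vinylboron ate complex 10 (not isolated)
Conditions: 5, Mg, THF, 45 °C; then 8 (1.1 equiv), THF, 0 °C to rt; NaOTf; then 7, Pd(OAc)2 (2 mol%), (Rp,Rp)-MandyPhos (1,1'-bis(diphenylphosphino)-2,2'-bis[α-(dimethylamino)benzyl]ferrocene, C52H50FeN2P2, 2.4 mol%), THF, 60 °C
Reagents that add atoms: none
Why: Oxidative addition of triflate 7 to zerovalent palladium gives a cationic aryl–palladium complex that binds the vinyl group of borate 10 and triggers an anti-periplanar 1,2-shift of the primary alkyl group from boron to the α-carbon, which forms the C3–C1' bond and a C4–Pd bond; reductive elimination then forms the C4–C4a bond and returns zerovalent palladium. The closest known reaction type is the palladium/MandyPhos-catalysed enantioselective conjunctive cross-coupling of Grignard-derived vinylboron ate complexes with aryl triflates, applied here to a new substrate pair. No ring is closed in this step. The C3 stereocentre is set under catalyst control: the chiral bisphosphine decides which face of the vinyl group carries palladium and the alkyl group must migrate to the opposite face, so one enantiomer of the secondary boronate should result. The step needs the metallate shift to outrun direct vinyl transfer to palladium (Suzuki-type styrene formation) and needs carbon, not a pinacol oxygen, to migrate; the first is secured by the halide-poor cationic palladium centre (triflate electrophile, NaOTf removes bromide) and the chelating ligand, the second by the far higher migratory aptitude of the alkyl group. The methyl ester of 7 is safe because the Grignard reagent is consumed in borate formation by the slight excess of 8 before 7 is added.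

Step 5
Reactants: 11 methyl 2-[(2R)-8-(2-butyl-1,3-dioxolan-2-yl)-2-(4,4,5,5-tetramethyl-1,3,2-dioxaborolan-2-yl)octyl]-4,6-dimethoxybenzoate
Product: 13 (3R)-6,8-dimethoxy-3-(7-oxoundecyl)-3,4-dihydro-1H-isochromen-1-one, via hydroxy ester 12 (not isolated)
Conditions: 30% H2O2, 3 M NaOH, THF, 0 °C to rt; Na2S2O3; then 3 M HCl to pH 1, THF, 45 °C
Reagents that add atoms: hydrogen peroxide, OO; water, O
Why: Stereoretentive oxidation of the secondary C–B bond (1,2-shift of C3 from boron to oxygen) should give (R)-carbinol 12, whose oxygen acylates on the ortho ester to close the six-membered lactone (lactonisation with loss of methanol, completed on acidification), while the aqueous acid hydrolyses the dioxolane to the ketone; C3 is not epimerisable in either medium.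

Step 6
Reactants: 13 (3R)-6,8-dimethoxy-3-(7-oxoundecyl)-3,4-dihydro-1H-isochromen-1-one
Product: 14 (3R)-8-hydroxy-6-methoxy-3-(7-oxoundecyl)-3,4-dihydro-1H-isochromen-1-one
Conditions: BCl3 (1 M in CH2Cl2, 2 equiv), CH2Cl2, −78 °C to 0 °C; then H2O
Reagents that add atoms: none
Why: Chelation-directed aryl methyl ether cleavage: BCl3 binds between the lactone carbonyl and the peri 8-methoxy oxygen, so chloride should remove only that methyl group and leave the 6-methoxy group, the lactone, the ketone and C3 untouched.

Compound list
1 | 7-bromoheptanenitrile | N#CCCCCCCBr | starting material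
2 | n-butylmagnesium chloride | CCCC[Mg]Cl | starting material
3 | chloromagnesium ketimide of 11-bromoundecan-5-one | CCCCC(=N[Mg]Cl)CCCCCCBr | intermediate
4 | 11-bromoundecan-5-one | CCCCC(=O)CCCCCCBr | intermediate
5 | 2-(6-bromohexyl)-2-butyl-1,3-dioxolane | CCCCC1(OCCO1)CCCCCCBr | intermediate
6 | methyl 2-hydroxy-4,6-dimethoxybenzoate | COC(=O)c1c(O)cc(OC)cc1OC | starting material
7 | methyl 2,4-dimethoxy-6-{[(trifluoromethyl)sulfonyl]oxy}benzoate | COC(=O)c1c(OC)cc(OC)cc1OS(=O)(=O)C(F)(F)F | intermediate
8 | 2-ethenyl-4,4,5,5-tetramethyl-1,3,2-dioxaborolane | C=CB1OC(C)(C)C(C)(C)O1 | starting material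
9 | [6-(2-butyl-1,3-dioxolan-2-yl)hexyl]magnesium bromide | CCCCC1(OCCO1)CCCCCC[Mg]Br | intermediate
10 | bromomagnesium [6-(2-butyl-1,3-dioxolan-2-yl)hexyl](ethenyl)(pinacolato)borate | CCCCC1(OCCO1)CCCCCC[B-]2(C=C)OC(C)(C)C(C)(C)O2.[Mg+]Br | intermediate
11 | methyl 2-[(2R)-8-(2-butyl-1,3-dioxolan-2-yl)-2-(4,4,5,5-tetramethyl-1,3,2-dioxaborolan-2-yl)octyl]-4,6-dimethoxybenzoate | CCCCC1(OCCO1)CCCCCC[C@@H](B2OC(C)(C)C(C)(C)O2)Cc2cc(OC)cc(OC)c2C(=O)OC | intermediate
12 | methyl 2-[(2R)-8-(2-butyl-1,3-dioxolan-2-yl)-2-hydroxyoctyl]-4,6-dimethoxybenzoate | CCCCC1(OCCO1)CCCCCC[C@@H](O)Cc2cc(OC)cc(OC)c2C(=O)OC | intermediate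
13 | (3R)-6,8-dimethoxy-3-(7-oxoundecyl)-3,4-dihydro-1H-isochromen-1-one | CCCCC(=O)CCCCCC[C@@H]1Cc2cc(OC)cc(OC)c2C(=O)O1 | intermediate
14 | (3R)-8-hydroxy-6-methoxy-3-(7-oxoundecyl)-3,4-dihydro-1H-isochromen-1-one | CCCCC(=O)CCCCCC[C@@H]1Cc2cc(OC)cc(O)c2C(=O)O1 | target

Total step count: 6
Longest linear sequence: 5 steps (steps 1, 2, 4, 5, 6); the aryl branch (steps 3, 4, 5, 6) is 4 steps.

Steps most likely to fail

Step 4. Three processes may intervene. The vinyl group may transfer directly to palladium in place of the metallate shift. Residual halide from the Grignard reagent may erode enantioselectivity. Oxidative addition of the ortho-ester-substituted, electron-rich triflate may be sluggish. The fallback keeps the C3–C1' bond construction but changes it to a catalytic asymmetric alkylzinc addition; it sets out from 7 and 5 and comes back at 12. Triflate 7 would be allylated by Stille coupling (allyltributylstannane, Pd(PPh3)4, LiCl, DMF, 90 °C) to methyl 2-allyl-4,6-dimethoxybenzoate F1. Lemieux–Johnson cleavage (OsO4 cat., NaIO4, 2,6-lutidine, dioxane–H2O) would then give methyl 2,4-dimethoxy-6-(2-oxoethyl)benzoate F2. Bromide 5 would be taken through Grignard reagent 9 (Mg, THF) and ZnCl2 (0.5 equiv), with 1,4-dioxane added to precipitate the magnesium halides, to bis[6-(2-butyl-1,3-dioxolan-2-yl)hexyl]zinc F3. Addition of F3 to F2 with Ti(OiPr)4 and catalytic (1S,2S)-1,2-bis(trifluoromethanesulfonamido)cyclohexane (toluene, −20 °C) is expected, on the established facial model for this ligand, to give (R)-hydroxy ester 12. Compound 12 then enters the acid stage of step 5.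

Step 6. Regiocontrol of the ether cleavage may be lost (partial cleavage of the 6-methoxy group or incomplete reaction), or the Lewis acid may promote side reactions at the ketone. The fallback replaces selective cleavage by exhaustive cleavage followed by selective re-methylation; it sets out from 13 and comes back at 14. BBr3 (3 equiv, CH2Cl2, −78 °C to rt) would give (3R)-6,8-dihydroxy-3-(7-oxoundecyl)-3,4-dihydro-1H-isochromen-1-one F4. MeI (1.1 equiv) and K2CO3 in acetone at rt should then methylate only the free 6-hydroxyl, because the 8-hydroxyl is held in a hydrogen bond to the lactone carbonyl, and so give 14.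

Step 1. The Grignard reagent may deprotonate the nitrile at its α-position or couple with the alkyl bromide, so that conversion to the ketimide stays low. The fallback builds the ketone by aldehyde addition and oxidation; it sets out from 1 and 2 and comes back at 4. Nitrile 1 would be reduced with i-Bu2AlH (toluene, −78 °C) to the N-(diisobutylalumino)aldimine F5, which is hydrolysed on work-up (dilute HCl) to 7-bromoheptanal F6. Addition of 2 (THF, −78 °C) would give 11-bromoundecan-5-ol F7, and Dess–Martin periodinane (CH2Cl2, rt) would oxidise it to 4.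

Further compounds
F1 | step 4 | methyl 2-allyl-4,6-dimethoxybenzoate | COC(=O)c1c(OC)cc(OC)cc1CC=C
F2 | step 4 | methyl 2,4-dimethoxy-6-(2-oxoethyl)benzoate | COC(=O)c1c(OC)cc(OC)cc1CC=O
F3 | step 4 | bis[6-(2-butyl-1,3-dioxolan-2-yl)hexyl]zinc | CCCCC1(CCCCCC[Zn]CCCCCCC2(CCCC)OCCO2)OCCO1
F4 | step 6 | (3R)-6,8-dihydroxy-3-(7-oxoundecyl)-3,4-dihydro-1H-isochromen-1-one | CCCCC(=O)CCCCCC[C@@H]1Cc2cc(O)cc(O)c2C(=O)O1
F5 | step 1 | N-(diisobutylalumino)-7-bromoheptan-1-imine | BrCCCCCCC=N[Al](CC(C)C)CC(C)C
F6 | step 1 | 7-bromoheptanal | O=CCCCCCCBr
F7 | step 1 | 11-bromoundecan-5-ol | CCCCC(O)CCCCCCBr
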